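**Retrosynthetic overview**

1. Target ⇒ primary O‑acetylation, desilylation and lactonisation after reductive removal of an oxazolidinone ⇒ Evans syn‑aldol of imide 18 with ethyl glyoxylate (sets the lactone CH and CH–OH) ⇒ 1,4‑addition of the alkenyl metal from methyl ketone 9 (Shapiro) to enoyl imide 15, which makes the C(=CH2)–CH(CH2O) bond and sets that CH.
2. Ketone 9 ⇒ silyl ether 7 (octahydroindene numbering: C1 = CH carrying the side chain, C2 and C3 = CH2, C3a = CH, C4 = CMe2, C7a = C–CH3) ⇒ cyclopentane closed last at C2–C3: cyclic hydroboration of 1,4‑diene 5 to borinane 6, then AgNO3/KOH coupling of the two boron‑bound carbons with loss of boron (ring contraction, six to five).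
3. Enabling feature: in the ring C1–C2–C3–C3a–C7a, C2 and C3 are adjacent unsubstituted CH2 groups, each bonded to a CH (C1, C3a) on quaternary C7a. C1–H/C2 and C3a–H/C3 are therefore the anti‑Markovnikov H–B adducts of two methylidene groups, and one boron atom can hold C2 and C3 in a six‑membered ring (B, C2, C1, C7a, C3a, C3) before it is expelled.
4. Diene 5 ⇒ Wittig methylenation of ketone 4 ⇒ Pd‑catalysed enantioselective α‑alkenylation of 2,2,6‑trimethylcyclohexanone 3 with bromide 2 (sets C7a).
5. Order of rings: cyclohexane (bought in 3) → borinane (temporary, step 4) → cyclopentane (step 4, trans fusion set) → butyrolactone (step 13).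

Key step: step 4

Assumption: step 4 should give 7 together with its C1 epimer; 7 and 8 are drawn and named with the C1 configuration of the target, and the pair is converged at ketone 9 (step 6).

**Route**

Step 1
Reactants: 1 2-bromoprop-2-en-1-ol
Product: 2 [(2-bromoprop-2-en-1-yl)oxy](tert-butyl)dimethylsilane
Conditions: TBSCl, imidazole, CH2Cl2, 0 to 23 °C
Reagents that add atoms: tert-butyldimethylsilyl chloride, CC(C)(C)[Si](C)(C)Cl
Why: Standard silylation of a primary allylic alcohol, which masks the oxygen through the basic and hydridic steps that follow.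

Step 2
Reactants: 2 [(2-bromoprop-2-en-1-yl)oxy](tert-butyl)dimethylsilane; 3 2,2,6-trimethylcyclohexan-1-one (racemic)
Product: 4 (2R)-2-[3-{[tert-butyl(dimethyl)silyl]oxy}prop-1-en-2-yl]-2,6,6-trimethylcyclohexan-1-one
Conditions: Pd2(dba)3 (2.5 mol %), one antipode of 2-(dicyclohexylphosphino)-2′-(dimethylamino)-1,1′-binaphthyl (6 mol %), NaOtBu, toluene, 60 °C
Reagents that add atoms: none
Why: Pd-catalysed asymmetric α-alkenylation of a ketone enolate (oxidative addition of zerovalent palladium to the C–Br bond, transmetalation with the only possible enolate of 3, reductive elimination) should create quaternary C7a; the chiral monophosphine differentiates the enolate faces (the antipode giving (R)-4 is fixed by running both), and the gem-dimethyl group blocks the other α-position.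

Step 3
Reactants: 4 (2R)-2-[3-{[tert-butyl(dimethyl)silyl]oxy}prop-1-en-2-yl]-2,6,6-trimethylcyclohexan-1-one
Product: 5 tert-butyl(dimethyl)({2-[(1S)-1,3,3-trimethyl-2-methylidenecyclohexyl]prop-2-en-1-yl}oxy)silane
Conditions: Ph3PCH3Br, KOtBu, toluene, 100 °C
Reagents that add atoms: methyltriphenylphosphonium bromide, C[P+](c1ccccc1)(c1ccccc1)c1ccccc1.[Br-]
Why: Wittig methylenation with the ylide made by KOtBu at elevated temperature, the usual recourse for hindered ketones; the ketone is non-enolisable, so neither enolisation nor alkene migration can compete and C7a is untouched.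

Step 4
Reactants: 5 tert-butyl(dimethyl)({2-[(1S)-1,3,3-trimethyl-2-methylidenecyclohexyl]prop-2-en-1-yl}oxy)silane
Product: 7 tert-butyl(dimethyl){[(1S,3aS,7aS)-4,4,7a-trimethyloctahydro-1H-inden-1-yl]methoxy}silane, via borinane 6 (not isolated)
Conditions: BH3·THF (1.05 equiv), THF, 0.02 M, 0 to 23 °C; then KOH (aq), AgNO3 (aq, 2.2 equiv), 0 to 23 °C
Reagents that add atoms: none
Why: BH3 adds anti-Markovnikov to the less hindered side-chain methylidene (B to C2, H to C1) and the monoalkylborane then adds intramolecularly to the ring methylidene (B to C3, H to C3a), closing the six-membered borinane 6 (ring of B, C2, C1, C7a, C3a, C3; 6-endo cyclic hydroboration); hydroxide and AgNO3 then transfer both boron-bound primary carbons to silver, and collapse of the alkylsilver pair (radical recombination or reductive elimination) forms C2–C3, so the cyclopentane is closed by contraction of the borinane with extrusion of the boron atom. The closest known reaction types are the cyclic hydroboration of 1,4-dienes to borinanes and the alkaline AgNO3 coupling of organoboranes, whose intramolecular form converts hydroborated α,ω-dienes into five- to seven-membered carbocycles. C3a is controlled by the tether: its hydrogen comes from boron held on C2, hence from the face of the C7a–C1 bond, which places H-3a trans to the C7a methyl group (trans ring fusion). C1 is created in the first, intermolecular B–H addition with only the bias of the adjacent quaternary C7a, so its epimer is expected alongside and the centre is secured at ketone 9. The step needs tail-to-tail C2–C3 pairing instead of intermolecular coupling, secured because both carbons are ligands of one boron atom within a ring (high dilution for the hydroboration), and it needs boron on the terminal carbons only, which the 1,1-disubstitution of both alkenes and the quaternary neighbours C7a and C4 enforce. C7a is not touched and the silyl ether should survive cold aqueous KOH.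

Step 5
Reactants: 7 tert-butyl(dimethyl){[(1S,3aS,7aS)-4,4,7a-trimethyloctahydro-1H-inden-1-yl]methoxy}silane
Product: 8 (1S,3aS,7aS)-4,4,7a-trimethyloctahydro-1H-indene-1-carboxylic acid
Conditions: CrO3, H2SO4 (aq), acetone, 0 to 23 °C
Reagents that add atoms: water, O
Why: Jones oxidation, in which the acidic aqueous medium cleaves the primary silyl ether and CrO3 oxidises the alcohol through the aldehyde hydrate to the acid; the molecule carries no other oxidisable group, and C3a and C7a cannot epimerise.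

Step 6
Reactants: 8 (1S,3aS,7aS)-4,4,7a-trimethyloctahydro-1H-indene-1-carboxylic acid
Product: 9 1-[(1S,3aS,7aS)-4,4,7a-trimethyloctahydro-1H-inden-1-yl]ethan-1-one
Conditions: MeLi (2.5 equiv), Et2O, 0 to 23 °C; aq HCl; then NaOMe (0.3 equiv), MeOH, 23 °C
Reagents that add atoms: methyllithium, [Li]C
Why: Addition of MeLi to the lithium carboxylate gives a stable dilithio gem-diolate that releases the methyl ketone on hydrolysis (classical acid-to-methyl-ketone conversion); methoxide then equilibrates C1 through its enolate to the acetyl group cis to the C7a methyl (thermodynamic control, the preference known for 17β-acetyl groups of 20-oxopregnanes), the minor epimer being separated and recycled.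

Step 7
Reactants: 9 1-[(1S,3aS,7aS)-4,4,7a-trimethyloctahydro-1H-inden-1-yl]ethan-1-one
Product: 10 N′-{(1E)-1-[(1S,3aS,7aS)-4,4,7a-trimethyloctahydro-1H-inden-1-yl]ethylidene}-2,4,6-tri(propan-2-yl)benzenesulfonohydrazide
Conditions: 2,4,6-triisopropylbenzenesulfonyl hydrazide, HCl (cat.), THF–MeOH, 23 °C
Reagents that add atoms: 2,4,6-tri(propan-2-yl)benzenesulfonohydrazide, CC(C)c1cc(C(C)C)c(S(=O)(=O)NN)c(C(C)C)c1
Why: Acid-catalysed condensation to the arylsulfonylhydrazone needed for the Shapiro reaction; the sulfonamide nitrogen should lie anti to the bulky ring (E), which later directs deprotonation to the methyl group.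

Step 8
Reactants: 11 (4S)-4-benzyl-1,3-oxazolidin-2-one; 12 prop-2-enoyl chloride
Product: 13 (4S)-4-benzyl-3-(prop-2-enoyl)-1,3-oxazolidin-2-one
Conditions: MeMgBr, THF, 0 °C; then 12, −78 to 0 °C
Reagents that add atoms: none
Why: N-acylation of the bromomagnesium salt of the oxazolidinone with the acid chloride, the standard preparation of N-enoyl imides.

Step 9
Reactants: 13 (4S)-4-benzyl-3-(prop-2-enoyl)-1,3-oxazolidin-2-one; 14 tert-butyl(dimethyl)(prop-2-en-1-yloxy)silane
Product: 15 (4S)-4-benzyl-3-[(2E)-4-{[tert-butyl(dimethyl)silyl]oxy}but-2-enoyl]-1,3-oxazolidin-2-one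
Conditions: second-generation Grubbs catalyst (H2IMes)(PCy3)Cl2Ru=CHPh (3 mol %), 14 (3 equiv), CH2Cl2, 40 °C
Reagents that add atoms: none
Why: Olefin cross-metathesis between an electron-poor acryloyl partner and an excess of an electron-rich allyl ether, which should be selective for the cross product and for the E alkene.

Step 10
Reactants: 10 N′-{(1E)-1-[(1S,3aS,7aS)-4,4,7a-trimethyloctahydro-1H-inden-1-yl]ethylidene}-2,4,6-tri(propan-2-yl)benzenesulfonohydrazide; 15 (4S)-4-benzyl-3-[(2E)-4-{[tert-butyl(dimethyl)silyl]oxy}but-2-enoyl]-1,3-oxazolidin-2-one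
Product: 18 (4S)-4-benzyl-3-[(3R)-3-({[tert-butyl(dimethyl)silyl]oxy}methyl)-4-[(1R,3aS,7aS)-4,4,7a-trimethyloctahydro-1H-inden-1-yl]pent-4-enoyl]-1,3-oxazolidin-2-one, via alkenyllithium 16 (not isolated), via alkenylmagnesium bromide 17 (not isolated)
Conditions: n-BuLi (2.1 equiv), THF, −78 to 0 °C; MgBr2·OEt2, −78 °C; CuBr·SMe2 (0.2 equiv), 15, THF–Me2S, −78 to −20 °C; aq NH4Cl
Reagents that add atoms: none
Why: The Shapiro reaction (dianion by deprotonation at N–H and at the methyl group, loss of sulfinate and N2) gives the 1,1-disubstituted alkenyllithium 16, which after transmetalation adds under copper catalysis in 1,4-fashion to the magnesium-chelated s-cis enoyl imide on the face away from the benzyl group; this sets the CH(CH2O) stereocentre by auxiliary control and brings in the C=CH2 unit without a ketone methylenation, while C1 is no longer acidic.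

Step 11
Reactants: 18 (4S)-4-benzyl-3-[(3R)-3-({[tert-butyl(dimethyl)silyl]oxy}methyl)-4-[(1R,3aS,7aS)-4,4,7a-trimethyloctahydro-1H-inden-1-yl]pent-4-enoyl]-1,3-oxazolidin-2-one; 19 ethyl 2-oxoacetate
Product: 20 ethyl (2S,3S,4R)-3-{[(4S)-4-benzyl-2-oxo-1,3-oxazolidin-3-yl]carbonyl}-4-({[tert-butyl(dimethyl)silyl]oxy}methyl)-2-hydroxy-5-[(1R,3aS,7aS)-4,4,7a-trimethyloctahydro-1H-inden-1-yl]hex-5-enoate
Conditions: Bu2BOTf, i-Pr2NEt, CH2Cl2, −78 to 0 °C; then 19, −78 to 0 °C; pH 7 buffer, MeOH
Reagents that add atoms: none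
Why: Evans syn-aldol reaction, in which the Z-boron enolate reacts through a chair transition state on the face fixed by the (S)-benzyl auxiliary and so sets both future lactone stereocentres (ring CH and CH–OH) in the syn relation that becomes trans in the lactone.

Step 12
Reactants: 20 ethyl (2S,3S,4R)-3-{[(4S)-4-benzyl-2-oxo-1,3-oxazolidin-3-yl]carbonyl}-4-({[tert-butyl(dimethyl)silyl]oxy}methyl)-2-hydroxy-5-[(1R,3aS,7aS)-4,4,7a-trimethyloctahydro-1H-inden-1-yl]hex-5-enoate
Product: 21 ethyl (2S,3S,4R)-3-{[(4S)-4-benzyl-2-oxo-1,3-oxazolidin-3-yl]carbonyl}-4-({[tert-butyl(dimethyl)silyl]oxy}methyl)-2-[(triethylsilyl)oxy]-5-[(1R,3aS,7aS)-4,4,7a-trimethyloctahydro-1H-inden-1-yl]hex-5-enoate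
Conditions: TESOTf, 2,6-lutidine, CH2Cl2, −78 °C
Reagents that add atoms: triethylsilyl trifluoromethanesulfonate, CC[Si](CC)(CC)OS(=O)(=O)C(F)(F)F
Why: Silylation of the secondary alcohol, so that the neighbouring ethyl ester is not reduced by hydroxyl-directed hydride delivery in step 13.

Step 13
Reactants: 21 ethyl (2S,3S,4R)-3-{[(4S)-4-benzyl-2-oxo-1,3-oxazolidin-3-yl]carbonyl}-4-({[tert-butyl(dimethyl)silyl]oxy}methyl)-2-[(triethylsilyl)oxy]-5-[(1R,3aS,7aS)-4,4,7a-trimethyloctahydro-1H-inden-1-yl]hex-5-enoate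
Product: 23 (3S,4R)-4-[(2R)-1-{[tert-butyl(dimethyl)silyl]oxy}-3-[(1R,3aS,7aS)-4,4,7a-trimethyloctahydro-1H-inden-1-yl]but-3-en-2-yl]-3-[(triethylsilyl)oxy]oxolan-2-one, via hydroxy ester 22 (not isolated)
Conditions: LiBH4, MeOH (1 equiv), Et2O, 0 °C; then PPTS (cat.), CH2Cl2, 23 °C
Reagents that add atoms: none
Why: Chemoselective LiBH4 reduction of the N-acyl oxazolidinone (more electrophilic than the hindered α-silyloxy ester) should free the primary alcohol and the auxiliary, and the γ-hydroxy ester 22 then closes to the five-membered lactone by acyl substitution under mild acid without touching a stereocentre.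

Step 14
Reactants: 23 (3S,4R)-4-[(2R)-1-{[tert-butyl(dimethyl)silyl]oxy}-3-[(1R,3aS,7aS)-4,4,7a-trimethyloctahydro-1H-inden-1-yl]but-3-en-2-yl]-3-[(triethylsilyl)oxy]oxolan-2-one
Product: 24 (3S,4R)-3-hydroxy-4-[(2R)-1-hydroxy-3-[(1R,3aS,7aS)-4,4,7a-trimethyloctahydro-1H-inden-1-yl]but-3-en-2-yl]oxolan-2-one
Conditions: HF·pyridine, pyridine, THF, 0 to 23 °C
Reagents that add atoms: none
Why: Fluoride-mediated cleavage of both silyl ethers under buffered conditions that should leave the lactone and the 1,1-disubstituted alkene untouched.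

Step 15
Reactants: 24 (3S,4R)-3-hydroxy-4-[(2R)-1-hydroxy-3-[(1R,3aS,7aS)-4,4,7a-trimethyloctahydro-1H-inden-1-yl]but-3-en-2-yl]oxolan-2-one
Product: 25 (2R)-2-[(3R,4S)-4-hydroxy-5-oxooxolan-3-yl]-3-[(1R,3aS,7aS)-4,4,7a-trimethyloctahydro-1H-inden-1-yl]but-3-en-1-yl acetate
Conditions: AcCl (1.05 equiv), 2,4,6-collidine, CH2Cl2, −78 °C
Reagents that add atoms: acetyl chloride, CC(Cl)=O
Why: Selective acylation of the primary alcohol at low temperature with a hindered base; the secondary α-hydroxy-lactone OH is sterically and electronically much less nucleophilic and should remain free.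

**Compound list**

1 | 2-bromoprop-2-en-1-ol | C=C(Br)CO | starting material
2 | [(2-bromoprop-2-en-1-yl)oxy](tert-butyl)dimethylsilane | C=C(Br)CO[Si](C)(C)C(C)(C)C | intermediate
3 | 2,2,6-trimethylcyclohexan-1-one (racemic) | CC1CCCC(C)(C)C1=O | starting material
4 | (2R)-2-[3-{[tert-butyl(dimethyl)silyl]oxy}prop-1-en-2-yl]-2,6,6-trimethylcyclohexan-1-one | C=C(CO[Si](C)(C)C(C)(C)C)[C@@]1(C)CCCC(C)(C)C1=O | intermediate
5 | tert-butyl(dimethyl)({2-[(1S)-1,3,3-trimethyl-2-methylidenecyclohexyl]prop-2-en-1-yl}oxy)silane | C=C(CO[Si](C)(C)C(C)(C)C)[C@@]1(C)CCCC(C)(C)C1=C | intermediate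
6 | trans-fused B–H borinane: compound 7 with a BH unit inserted between C2 and C3 (six-membered ring B, C2, C1, C7a, C3a, C3; ring stereocentres as in 7) | CC(C)(C)[Si](C)(C)OC[C@H]1C[BH]C[C@H]2C(C)(C)CCC[C@]12C | intermediate
7 | tert-butyl(dimethyl){[(1S,3aS,7aS)-4,4,7a-trimethyloctahydro-1H-inden-1-yl]methoxy}silane | CC(C)(C)[Si](C)(C)OC[C@H]1CC[C@H]2C(C)(C)CCC[C@]12C | intermediate
8 | (1S,3aS,7aS)-4,4,7a-trimethyloctahydro-1H-indene-1-carboxylic acid | OC(=O)[C@H]1CC[C@H]2C(C)(C)CCC[C@]12C | intermediate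
9 | 1-[(1S,3aS,7aS)-4,4,7a-trimethyloctahydro-1H-inden-1-yl]ethan-1-one | CC(=O)[C@H]1CC[C@H]2C(C)(C)CCC[C@]12C | intermediate
10 | N′-{(1E)-1-[(1S,3aS,7aS)-4,4,7a-trimethyloctahydro-1H-inden-1-yl]ethylidene}-2,4,6-tri(propan-2-yl)benzenesulfonohydrazide | C/C(=N\NS(=O)(=O)c1c(C(C)C)cc(C(C)C)cc1C(C)C)[C@H]1CC[C@H]2C(C)(C)CCC[C@]12C | intermediate
11 | (4S)-4-benzyl-1,3-oxazolidin-2-one | O=C1N[C@@H](Cc2ccccc2)CO1 | starting material
12 | prop-2-enoyl chloride | C=CC(Cl)=O | starting material
13 | (4S)-4-benzyl-3-(prop-2-enoyl)-1,3-oxazolidin-2-one | C=CC(=O)N1[C@@H](Cc2ccccc2)COC1=O | intermediate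
14 | tert-butyl(dimethyl)(prop-2-en-1-yloxy)silane | C=CCO[Si](C)(C)C(C)(C)C | starting material
15 | (4S)-4-benzyl-3-[(2E)-4-{[tert-butyl(dimethyl)silyl]oxy}but-2-enoyl]-1,3-oxazolidin-2-one | CC(C)(C)[Si](C)(C)OC/C=C/C(=O)N1[C@@H](Cc2ccccc2)COC1=O | intermediate
16 | alkenyllithium: ketone 9 with C(=O)CH3 replaced by C(Li)=CH2 (ring stereocentres unchanged) | [Li]C(=C)[C@H]1CC[C@H]2C(C)(C)CCC[C@]12C | intermediate
17 | alkenylmagnesium bromide: 16 with Li replaced by MgBr | Br[Mg]C(=C)[C@H]1CC[C@H]2C(C)(C)CCC[C@]12C | intermediate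
18 | (4S)-4-benzyl-3-[(3R)-3-({[tert-butyl(dimethyl)silyl]oxy}methyl)-4-[(1R,3aS,7aS)-4,4,7a-trimethyloctahydro-1H-inden-1-yl]pent-4-enoyl]-1,3-oxazolidin-2-one | C=C([C@H]1CC[C@H]2C(C)(C)CCC[C@]12C)[C@H](CO[Si](C)(C)C(C)(C)C)CC(=O)N1[C@@H](Cc2ccccc2)COC1=O | intermediate
19 | ethyl 2-oxoacetate (ethyl glyoxylate) | CCOC(=O)C=O | starting material
20 | ethyl (2S,3S,4R)-3-{[(4S)-4-benzyl-2-oxo-1,3-oxazolidin-3-yl]carbonyl}-4-({[tert-butyl(dimethyl)silyl]oxy}methyl)-2-hydroxy-5-[(1R,3aS,7aS)-4,4,7a-trimethyloctahydro-1H-inden-1-yl]hex-5-enoate | C=C([C@H]1CC[C@H]2C(C)(C)CCC[C@]12C)[C@H](CO[Si](C)(C)C(C)(C)C)[C@@H]([C@H](O)C(=O)OCC)C(=O)N1[C@@H](Cc2ccccc2)COC1=O | intermediate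
21 | ethyl (2S,3S,4R)-3-{[(4S)-4-benzyl-2-oxo-1,3-oxazolidin-3-yl]carbonyl}-4-({[tert-butyl(dimethyl)silyl]oxy}methyl)-2-[(triethylsilyl)oxy]-5-[(1R,3aS,7aS)-4,4,7a-trimethyloctahydro-1H-inden-1-yl]hex-5-enoate | C=C([C@H]1CC[C@H]2C(C)(C)CCC[C@]12C)[C@H](CO[Si](C)(C)C(C)(C)C)[C@@H]([C@H](O[Si](CC)(CC)CC)C(=O)OCC)C(=O)N1[C@@H](Cc2ccccc2)COC1=O | intermediate
22 | ethyl (2S,3R,4R)-4-({[tert-butyl(dimethyl)silyl]oxy}methyl)-3-(hydroxymethyl)-2-[(triethylsilyl)oxy]-5-[(1R,3aS,7aS)-4,4,7a-trimethyloctahydro-1H-inden-1-yl]hex-5-enoate | C=C([C@H]1CC[C@H]2C(C)(C)CCC[C@]12C)[C@H](CO[Si](C)(C)C(C)(C)C)[C@@H]([C@H](O[Si](CC)(CC)CC)C(=O)OCC)CO | intermediate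
23 | (3S,4R)-4-[(2R)-1-{[tert-butyl(dimethyl)silyl]oxy}-3-[(1R,3aS,7aS)-4,4,7a-trimethyloctahydro-1H-inden-1-yl]but-3-en-2-yl]-3-[(triethylsilyl)oxy]oxolan-2-one | C=C([C@H]1CC[C@H]2C(C)(C)CCC[C@]12C)[C@H](CO[Si](C)(C)C(C)(C)C)[C@@H]1COC(=O)[C@H]1O[Si](CC)(CC)CC | intermediate
24 | (3S,4R)-3-hydroxy-4-[(2R)-1-hydroxy-3-[(1R,3aS,7aS)-4,4,7a-trimethyloctahydro-1H-inden-1-yl]but-3-en-2-yl]oxolan-2-one | C=C([C@H]1CC[C@H]2C(C)(C)CCC[C@]12C)[C@H](CO)[C@@H]1COC(=O)[C@H]1O | intermediate
25 | (2R)-2-[(3R,4S)-4-hydroxy-5-oxooxolan-3-yl]-3-[(1R,3aS,7aS)-4,4,7a-trimethyloctahydro-1H-inden-1-yl]but-3-en-1-yl acetate (CNP0252518.2) | C=C([C@H]1CC[C@H]2C(C)(C)CCC[C@]12C)[C@H](COC(C)=O)[C@@H]1COC(=O)[C@H]1O | target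

**Step count and risks**

Total step count: 15. Longest linear sequence: 13 (steps 1–7 and 10–15; steps 8–9 make the side branch 15).

Steps most likely to fail, riskiest first:

Step 4 (boron extrusion). One boron–carbon bond may be lost to protonolysis or oxidation before the second carbon is handed to silver, so that C2 and C3 are never paired and open-chain alcohols or methyl groups result; chain-forming intermolecular hydroboration is a second drain. The fallback sets out from 5 and keeps the tether-controlled cyclic hydroboration to 6 but replaces the silver coupling. Oxidation of 6 with NaOH/H2O2 should give the 1,5-diol F1; I2, PPh3 and imidazole convert it into the diiodide F2; t-BuLi (2.2 equiv, pentane–Et2O, −78 °C) then effects lithium–iodine exchange at one terminus and 5-exo-tet displacement of the other iodide, closing the same C2–C3 bond. The fallback returns to the route at 7.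

Step 2 (α-alkenylation). Reductive elimination at the crowded tetrasubstituted enolate carbon may be slow, and the ligand may discriminate the enolate faces poorly. The fallback sets out from 2 and builds the quaternary centre by allylic substitution instead of enolate coupling. Commercial (2,6,6-trimethylcyclohex-1-en-1-yl)methanol is converted with ClP(O)(OEt)2 and pyridine into the allylic phosphate F3; bromide 2 is converted by t-BuLi and then Et2AlCl into the alkenylalane F4; enantioselective SN2′ substitution of F3 by F4 under NHC–Cu catalysis (CuCl2·2H2O with a chiral sulfonate-bearing imidazolinium salt) should form C7a and the ring methylidene at once. The fallback returns to the route at 5 and bypasses 4.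

Step 10 (Shapiro/1,4-addition). The alkenyllithium may be protonated by the solvent, and the hindered 1,1-disubstituted alkenyl group may transfer sluggishly so that 1,2-attack on the imide competes. The fallback sets out from 9 and replaces the organolithium/copper chemistry by boron/rhodium chemistry. KN(SiMe3)2 and PhNTf2 should give the kinetic enol triflate F5; Miyaura borylation (B2pin2, PdCl2(dppf), KOPh) gives the alkenyl pinacol boronate F6; Rh-catalysed 1,4-addition of F6 to 15 ([RhCl(cod)]2, KOH, dioxane–H2O, with a chiral diene ligand if the auxiliary alone does not control the face) returns to the route at 18.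

**Further compounds**

F1 | step 4 | 1,5-diol from oxidation of 6 (C2–OH and C3–OH; C1, C3a and C7a as in 7) | OC[C@H]1C(C)(C)CCC[C@]1(C)[C@H](CO)CO[Si](C)(C)C(C)(C)C
F2 | step 4 | 1,5-diiodide corresponding to F1 | IC[C@H]1C(C)(C)CCC[C@]1(C)[C@H](CI)CO[Si](C)(C)C(C)(C)C
F3 | step 2 | diethyl (2,6,6-trimethylcyclohex-1-en-1-yl)methyl phosphate | CCOP(=O)(OCC)OCC1=C(C)CCCC1(C)C
F4 | step 2 | [3-{[tert-butyl(dimethyl)silyl]oxy}prop-1-en-2-yl](diethyl)alumane | CC[Al](CC)C(=C)CO[Si](C)(C)C(C)(C)C
F5 | step 10 | 1-[(1S,3aS,7aS)-4,4,7a-trimethyloctahydro-1H-inden-1-yl]ethenyl trifluoromethanesulfonate (enol triflate of 9) | C=C(OS(=O)(=O)C(F)(F)F)[C@H]1CC[C@H]2C(C)(C)CCC[C@]12C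
F6 | step 10 | alkenyl pinacol boronate: F5 with OTf replaced by 4,4,5,5-tetramethyl-1,3,2-dioxaborolan-2-yl | C=C(B1OC(C)(C)C(C)(C)O1)[C@H]1CC[C@H]2C(C)(C)CCC[C@]12C
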